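**Retrosynthetic overview**

1. Labels: ring A = oxane (O1, C2 with two methyls, C3–Br, C4, C5, C6 quaternary); ring B = cyclohexane (C1' on C6, C2', C3'–Cl, C4' with methyl and Br, C5', C6').
2. Target ⇒ tertiary chlorohydrin ⇒ α-chloro ketone ⇒ 4-substituted cyclohex-2-enone: the trans C4'–Br/C3'–Cl pair is read as a former C4' carbonyl with a C2'=C3' double bond beside it.
3. Key disconnection: ring B of the enone is cut at C1'–C6' (Michael) and C2'–C3' (aldol) into a ring-A acetaldehyde and methyl vinyl ketone; forward, one amine-catalysed Robinson-type annulation closes ring B and sets C1'.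
4. Enabling feature: C1' is the only ring-B atom bonded to ring A and lies 1,4 to C4', so ring B is a latent 4-substituted cyclohex-2-enone and C1' the α-carbon of an aldehyde; its two arms (C2', C6') differ only remotely, so C1' cannot be relayed from C6 and is set by the catalyst.
5. Ring order: ring A first (step 1, 6-endo bromoetherification of (R)-linalool, C6 from the chiral pool), ring B last (step 4).

Key step: step 4

Remark: commercial (R)-(−)-linalool is assumed to be of high enantiomeric purity; any (S)-antipode carried along would become a diastereomer from step 4 onward and be removed there.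

Step 1
Reactants: 1 (R)-(−)-linalool, (3R)-3,7-dimethylocta-1,6-dien-3-ol
Product: 2 (3S,6R)-3-bromo-6-ethenyl-2,2,6-trimethyloxane
Conditions: 2,4,4,6-tetrabromocyclohexa-2,5-dien-1-one (TBCO), MeNO2, 0 °C → rt, dark
Reagents that add atoms: 2,4,4,6-tetrabromocyclohexa-2,5-dien-1-one, O=C1C(Br)=CC(Br)(Br)C=C1Br
Why: Bromoetherification, in which the trisubstituted alkene takes up Br+ much faster than the vinyl group and the tertiary hydroxyl opens the bromonium ion at the tertiary carbon in 6-endo fashion to close ring A; C6 is inherited from (R)-linalool, while C3 is set in a chair transition state with bromine equatorial that barely distinguishes axial methyl from axial vinyl at C6, so both C3 epimers (and some 5-exo oxolane) are expected and the (3S,6R) isomer 2 is isolated by chromatography.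

Step 2
Reactants: 2 (3S,6R)-3-bromo-6-ethenyl-2,2,6-trimethyloxane
Product: 4 (3S,6R)-3-bromo-6-(2-hydroxyethyl)-2,2,6-trimethyloxane, via alkylborane 3 (not isolated)
Conditions: 9-borabicyclo[3.3.1]nonane (9-BBN), THF, 0 °C → rt; then H2O2, aq NaOH, 0 °C
Reagents that add atoms: 9-borabicyclo[3.3.1]nonane (boron of 3), B1C2CCCC1CCC2; hydrogen peroxide (oxygen of 4), OO
Why: Hydroboration–oxidation, in which 9-BBN places boron on the unhindered terminal carbon of the vinyl group next to the quaternary centre and oxidation with retention gives the primary alcohol, no stereocentre being formed or touched and the hindered secondary bromide being inert to cold alkaline peroxide.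

Step 3
Reactants: 4 (3S,6R)-3-bromo-6-(2-hydroxyethyl)-2,2,6-trimethyloxane
Product: 5 (3S,6R)-3-bromo-2,2,6-trimethyl-6-(2-oxoethyl)oxane
Conditions: Dess–Martin periodinane, CH2Cl2, 0 °C → rt
Reagents that add atoms: none
Why: Dess–Martin oxidation stops at the aldehyde under near-neutral conditions that leave the β-alkoxy aldehyde, the tertiary ether and the bromide untouched, and no stereocentre is affected.

Step 4
Reactants: 5 (3S,6R)-3-bromo-2,2,6-trimethyl-6-(2-oxoethyl)oxane; 6 methyl vinyl ketone (but-3-en-2-one)
Product: 9 (3S,6R)-3-bromo-2,2,6-trimethyl-6-[(1R)-4-oxocyclohex-2-en-1-yl]oxane, via keto aldehyde 7 (not isolated), via ketol 8 (not isolated)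
Conditions: (S)-2-[diphenyl(trimethylsilyloxy)methyl]pyrrolidine (10 mol %), ethyl 3,4-dihydroxybenzoate (20 mol %), CH2Cl2, 4 °C; then LiOH·H2O (0.2 equiv), i-PrOH, 0 °C → rt
Reagents that add atoms: none
Why: The amine condenses with 5 to an (E)-enamine whose C1' adds to the terminal carbon of 6 (C1'–C6' bond); hydrolysis releases 7, whose methyl-ketone enolate then attacks the aldehyde carbon (C3'–C2' bond), and ketol 8 loses water to give the conjugated enone 9. The closest known reaction type is the amine-catalysed asymmetric Michael addition of aldehydes to vinyl ketones followed by intramolecular aldol condensation (an enantioselective Robinson-type annulation), as used to turn 3-methylbutanal into 4-isopropylcyclohex-2-enone. Ring B closes in 6-(enolexo)-exo-trig fashion. C1', the only new stereocentre, is set in the Michael step by the catalyst: its diphenyl(silyloxy)methyl group blocks one face of the s-trans (E)-enamine, so that the (S)-catalyst is expected to give (S)-7 and hence (1'R)-9. The step needs face selectivity at C1' and a single aldol pairing; the first is secured because the fully substituted C6 next to C1' enforces one enamine geometry while its methyl and ring CH2 are too alike to oppose the catalyst, the second because every other enolate–carbonyl pairing in 7 would close a four-membered ring. The C1'–H and the β-placed ring-A oxygen must survive, which is why the Michael stage is run cold with a weakly acidic co-catalyst and the condensation with substoichiometric LiOH·H2O.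

Step 5
Reactants: 9 (3S,6R)-3-bromo-2,2,6-trimethyl-6-[(1R)-4-oxocyclohex-2-en-1-yl]oxane
Product: 11 (3S,6R)-3-bromo-6-[(1R,3S)-3-chloro-4-oxocyclohexyl]-2,2,6-trimethyloxane, via lithium enolate 10 (not isolated)
Conditions: LiBH(s-Bu)3, THF, −78 °C; then N-chlorosuccinimide, −78 °C; AcOH quench
Reagents that add atoms: LiBH(s-Bu)3 (lithium of 10), [Li+].CCC(C)[BH-](C(C)CC)C(C)CC; N-chlorosuccinimide, ClN1C(=O)CCC1=O
Why: Conjugate reduction with in situ enolate chlorination, in which the hindered borohydride adds hydride to C2' of the β-unsubstituted enone to give the regiodefined enolate 10 (C3'=C4') and N-chlorosuccinimide then delivers chlorine to C3' along the axial trajectory of the half-chair that keeps ring A equatorial, which sets C3' with chlorine axial and trans to the C1' substituent.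

Step 6
Reactants: 11 (3S,6R)-3-bromo-6-[(1R,3S)-3-chloro-4-oxocyclohexyl]-2,2,6-trimethyloxane
Product: 12 (3S,6R)-3-bromo-6-[(1R,3S,4R)-3-chloro-4-hydroxy-4-methylcyclohexyl]-2,2,6-trimethyloxane
Conditions: CeCl3, MeMgBr, THF, −78 °C; H2O quench
Reagents that add atoms: methylmagnesium bromide, C[Mg]Br
Why: Organocerium 1,2-addition, in which the weakly basic methylcerium reagent adds to the C4' carbonyl without enolising (and epimerising) the α-chloro ketone, attack anti to the axial C3'–Cl bond being expected to give mainly the alcohol with methyl cis to ring A, although the configuration at C4' is erased in step 7.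

Step 7
Reactants: 12 (3S,6R)-3-bromo-6-[(1R,3S,4R)-3-chloro-4-hydroxy-4-methylcyclohexyl]-2,2,6-trimethyloxane
Product: 13 deoxy isocaespitol, (3S,6R)-3-bromo-6-[(1R,3S,4S)-4-bromo-3-chloro-4-methylcyclohexyl]-2,2,6-trimethyloxane
Conditions: Me3SiBr, CH2Cl2, −40 → 0 °C
Reagents that add atoms: bromotrimethylsilane, C[Si](C)(C)Br
Why: SN1-type substitution of a tertiary alcohol under neighbouring-group control, in which bromotrimethylsilane generates the C4' cation, the axial chlorine on C3' bridges or shields the face it occupies, and bromide enters C4' axially and anti to chlorine, which gives the trans-diaxial bromochloride with bromine cis to ring A whatever the C4' configuration of 12.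

**Compound list**

1 | (R)-(−)-linalool, (3R)-3,7-dimethylocta-1,6-dien-3-ol | O[C@@](C)(C=C)CCC=C(C)C | starting material
2 | (3S,6R)-3-bromo-6-ethenyl-2,2,6-trimethyloxane | CC1(C)O[C@@](C)(C=C)CC[C@@H]1Br | intermediate
3 | (3S,6S)-3-bromo-6-[2-(9-borabicyclo[3.3.1]nonan-9-yl)ethyl]-2,2,6-trimethyloxane (alkylborane, not isolated; geometry as in 2, the C6 descriptor changes only because boron ranks below carbon) | CC1(C)O[C@@](C)(CCB2C3CCCC2CCC3)CC[C@@H]1Br | intermediate
4 | (3S,6R)-3-bromo-6-(2-hydroxyethyl)-2,2,6-trimethyloxane | CC1(C)O[C@@](C)(CCO)CC[C@@H]1Br | intermediate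
5 | (3S,6R)-3-bromo-2,2,6-trimethyl-6-(2-oxoethyl)oxane | CC1(C)O[C@@](C)(CC=O)CC[C@@H]1Br | intermediate
6 | methyl vinyl ketone (but-3-en-2-one) | CC(=O)C=C | starting material
7 | (3S,6R)-3-bromo-6-[(2S)-1,5-dioxohexan-2-yl]-2,2,6-trimethyloxane (keto aldehyde, not isolated) | CC1(C)O[C@@](C)([C@@H](C=O)CCC(C)=O)CC[C@@H]1Br | intermediate
8 | (3S,6R)-3-bromo-6-[(1R)-2-hydroxy-4-oxocyclohexyl]-2,2,6-trimethyloxane (ketol, both C2' epimers, not isolated) | CC1(C)O[C@@](C)([C@@H]2CCC(=O)CC2O)CC[C@@H]1Br | intermediate
9 | (3S,6R)-3-bromo-2,2,6-trimethyl-6-[(1R)-4-oxocyclohex-2-en-1-yl]oxane | CC1(C)O[C@@](C)([C@@H]2CCC(=O)C=C2)CC[C@@H]1Br | intermediate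
10 | (3S,6R)-3-bromo-6-[(1R)-4-(lithiooxy)cyclohex-3-en-1-yl]-2,2,6-trimethyloxane (lithium enolate, not isolated) | CC1(C)O[C@@](C)([C@@H]2CCC([O-])=CC2)CC[C@@H]1Br.[Li+] | intermediate
11 | (3S,6R)-3-bromo-6-[(1R,3S)-3-chloro-4-oxocyclohexyl]-2,2,6-trimethyloxane | CC1(C)O[C@@](C)([C@@H]2CCC(=O)[C@@H](Cl)C2)CC[C@@H]1Br | intermediate
12 | (3S,6R)-3-bromo-6-[(1R,3S,4R)-3-chloro-4-hydroxy-4-methylcyclohexyl]-2,2,6-trimethyloxane | CC1(C)O[C@@](C)([C@@H]2CC[C@](O)(C)[C@@H](Cl)C2)CC[C@@H]1Br | intermediate
13 | deoxy isocaespitol, (3S,6R)-3-bromo-6-[(1R,3S,4S)-4-bromo-3-chloro-4-methylcyclohexyl]-2,2,6-trimethyloxane | CC1(C)O[C@@](C)([C@@H]2CC[C@](C)(Br)[C@@H](Cl)C2)CC[C@@H]1Br | target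

**Totals and risks**

Total step count: 7. Longest linear sequence: 7 steps (1 to 13).

The step most likely to fail is step 4. The catalyst may not fully control the enamine face next to the quaternary C6, and the configuration at C1' can be eroded by enolisation of 7 or γ-deprotonation of 9 while the condensation is completed. The same enolisation opens the way to β-elimination of the ring-A oxygen. The fallback no longer carries the C1' configuration through the annulation; it sets out from 9 and comes back at 11. Starting from 9 of whatever diastereomeric purity step 4 delivers (the annulation can then be run with an achiral amine and buffered acid, chosen only for yield), conjugate reduction with LiBH(s-Bu)3 and protonation should give the ketone (3S,6R)-3-bromo-2,2,6-trimethyl-6-(4-oxocyclohexyl)oxane F1, in which C1' is not a stereocentre. Deprotonation of one of its two α-methylene groups with lithium (S,S)-bis(1-phenylethyl)amide in the presence of Me3SiCl (base enantiomer chosen by analogy with 4-tert-butylcyclohexanone) should give the silyl enol ether (3S,6R)-3-bromo-2,2,6-trimethyl-6-[(1R)-4-(trimethylsilyloxy)cyclohex-3-en-1-yl]oxane F2. N-chlorosuccinimide then converts it into 11.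

Second is step 7. Ionisation at C4' is slowed by the adjacent chlorine, so loss of a proton from the cation, halide scrambling (bromide opening the chloronium ion at C3') or acid cleavage of the di-tertiary ether of ring A may compete. The fallback forms the C4'–Br bond by Markovnikov addition of HBr to an alkene instead of substitution at a carbinol carbon; it sets out from 11 and comes back at 13. Methylenation of 11 with Zn, CH2Br2 and TiCl4 should give (3S,6R)-3-bromo-6-[(1R,3S)-3-chloro-4-methylidenecyclohexyl]-2,2,6-trimethyloxane F3. One equivalent of HBr in CH2Cl2 at low temperature protonates the CH2 terminus, and bromide adds to C4' anti to the C3'–Cl bond to give 13.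

Third is step 5. Chlorination of enolate 10 may show poor facial selectivity (equatorial attack gives the C3' epimer), the α-chloro ketone may epimerise through its enol, and over-chlorination or 1,2-reduction may compete. The fallback brings chlorine in by electrophilic addition to an alkene instead of an enolate; it sets out from 9 and comes back at 13. Conjugate reduction of 9 with LiBH(s-Bu)3 and trapping with PhNTf2 should give the enol triflate (3S,6R)-3-bromo-2,2,6-trimethyl-6-[(1R)-4-(trifluoromethanesulfonyloxy)cyclohex-3-en-1-yl]oxane F4. Negishi coupling with Me2Zn and Pd(PPh3)4 should give (3S,6R)-3-bromo-2,2,6-trimethyl-6-[(1R)-4-methylcyclohex-3-en-1-yl]oxane F5. N-chlorosuccinimide in aqueous acetone should give, by Markovnikov trans-diaxial opening of the chloronium ion, the chlorohydrin (3S,6R)-3-bromo-6-[(1R,3S,4S)-3-chloro-4-hydroxy-4-methylcyclohexyl]-2,2,6-trimethyloxane F6, the C4' epimer of 12. Me3SiBr as in step 7, now assisted by the antiperiplanar chlorine, converts it into 13.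

**Further compounds**

F1 | step 4 | (3S,6R)-3-bromo-2,2,6-trimethyl-6-(4-oxocyclohexyl)oxane | CC1(C)O[C@@](C)(C2CCC(=O)CC2)CC[C@@H]1Br
F2 | step 4 | (3S,6R)-3-bromo-2,2,6-trimethyl-6-[(1R)-4-(trimethylsilyloxy)cyclohex-3-en-1-yl]oxane | CC1(C)O[C@@](C)([C@@H]2CCC(O[Si](C)(C)C)=CC2)CC[C@@H]1Br
F3 | step 7 | (3S,6R)-3-bromo-6-[(1R,3S)-3-chloro-4-methylidenecyclohexyl]-2,2,6-trimethyloxane | CC1(C)O[C@@](C)([C@@H]2CCC(=C)[C@@H](Cl)C2)CC[C@@H]1Br
F4 | step 5 | (3S,6R)-3-bromo-2,2,6-trimethyl-6-[(1R)-4-(trifluoromethanesulfonyloxy)cyclohex-3-en-1-yl]oxane | CC1(C)O[C@@](C)([C@@H]2CCC(OS(=O)(=O)C(F)(F)F)=CC2)CC[C@@H]1Br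
F5 | step 5 | (3S,6R)-3-bromo-2,2,6-trimethyl-6-[(1R)-4-methylcyclohex-3-en-1-yl]oxane | CC1(C)O[C@@](C)([C@@H]2CCC(C)=CC2)CC[C@@H]1Br
F6 | step 5 | (3S,6R)-3-bromo-6-[(1R,3S,4S)-3-chloro-4-hydroxy-4-methylcyclohexyl]-2,2,6-trimethyloxane | CC1(C)O[C@@](C)([C@@H]2CC[C@](C)(O)[C@@H](Cl)C2)CC[C@@H]1Br
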